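**Retrosynthetic overview** (germacrane numbering)
1. Target ⇐ 13‑O‑acetylation and ketal hydrolysis ⇐ ten‑membered ring closed last at C5=C6 by intramolecular vinylogous Knoevenagel condensation (butenolide C6H2 onto a C5 aldehyde; the ring forces the E‑ylidene).
2. C8 ester ⇐ CBS reduction of a C8 ketone, then acylation with (R)‑3‑chloro‑2‑hydroxy‑2‑methylpropanoic acid.
3. Key bond C8–C9 ⇐ acyl anion at C8 (Breslow intermediate of a 2‑silyloxyfuran‑masked butenolide aldehyde) adding to C9 of an isopropenyl ketone (enantioselective Stetter reaction; C10 set by proton transfer).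
4. Isopropenyl ketone ⇐ (R)‑linalool (C1–C5, C15, C4 stereocentre) via lavender lactone; aldehyde ⇐ 2‑butyne‑1,4‑diol by carbomagnesiation/carboxylation, ozonolysis and silylation.
5. Ring order: butenolide, then oxolane (lactone, later the 1,4‑epoxy ketal), then the ten‑membered carbocycle.

Assumption: atom labels follow germacrane numbering (C1 hemiketal carbon, C4 oxygenated quaternary carbon, C8 ester carbinol, C10 methine bearing CH3, C13 acetoxymethyl). The (5aS,10bR) triazolium antipode is taken to give 10R in step 6; its mirror image is used if the sense proves opposite.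

**Route**

Step 1
Reactants: 1 2-butyne-1,4-diol; 2 vinylmagnesium chloride
Product: 3 4-ethenyl-3-(hydroxymethyl)furan-2(5H)-one
Conditions: 2 (4 equiv), THF, reflux; CO2, 0 °C; 2 M HCl
Reagents that add atoms: carbon dioxide O=C=O
Why: hydroxyl-directed anti-carbomagnesiation of the alkynediol dialkoxide places vinyl and magnesium trans, so carboxylation of the chelated alkenylmagnesium and acidification lactonise directly to the α-(hydroxymethyl)-β-vinyl butenolide (no stereocentre).

Step 2
Reactants: 3 4-ethenyl-3-(hydroxymethyl)furan-2(5H)-one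
Product: 4 3-{[tert-butyl(dimethyl)silyl]oxymethyl}-4-ethenylfuran-2(5H)-one
Conditions: TBSCl, imidazole, DMF, 0 °C to rt
Reagents that add atoms: tert-butyldimethylsilyl chloride CC(C)(C)[Si](C)(C)Cl
Why: standard silylation of the primary allylic alcohol gives an ether that is a poor leaving group in the later enolate-type steps (no stereocentre).

Step 3
Reactants: 4 3-{[tert-butyl(dimethyl)silyl]oxymethyl}-4-ethenylfuran-2(5H)-one
Product: 6 5-{[tert-butyl(dimethyl)silyl]oxy}-4-{[tert-butyl(dimethyl)silyl]oxymethyl}furan-3-carbaldehyde, via formylbutenolide 5 (not isolated)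
Conditions: O3, CH2Cl2, −78 °C; PPh3; evaporate; Et3N, TBSOTf, CH2Cl2, −78 to 0 °C
Reagents that add atoms: ozone [O-][O+]=O; tert-butyldimethylsilyl trifluoromethanesulfonate CC(C)(C)[Si](C)(C)OS(=O)(=O)C(F)(F)F
Why: ozonolysis cleaves the terminal vinyl group in preference to the electron-poor tetrasubstituted butenolide alkene, and soft enolisation at the γ-CH2 (2-silyloxyfuran formation) turns the labile ene-dicarbonyl aldehyde into an aromatic furan-3-carbaldehyde (no stereocentre).

Step 4
Reactants: 7 (R)-(−)-linalool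
Product: 9 (5R)-5-ethenyl-5-methyloxolan-2-one, via lactol 8 (not isolated)
Conditions: O3 (1.0 equiv), CH2Cl2/MeOH, −78 °C; Me2S; crude, then 2,2,6,6-tetramethylpiperidin-1-oxyl (10 mol%), PhI(OAc)2, CH2Cl2, rt
Reagents that add atoms: ozone [O-][O+]=O
Why: ozone selects the electron-rich trisubstituted alkene over the vinyl group, the hydroxy aldehyde closes to the lactol, and nitroxyl-catalysed oxidation gives lavender lactone with the C4 stereocentre taken unchanged from the chiral pool.

Step 5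
Reactants: 9 (5R)-5-ethenyl-5-methyloxolan-2-one; 10 isopropenylmagnesium bromide
Product: 11 (6R)-6-hydroxy-2,6-dimethylocta-1,7-dien-3-one
Conditions: 10 (1.1 equiv), THF, −78 °C; aq. NH4Cl
Reagents that add atoms: none
Why: Grignard mono-addition to a γ-lactone stops at the magnesium hemiketalate at −78 °C and gives, on quench, the γ-hydroxy α-methyl enone (in equilibrium with its cyclic hemiketal), C4 untouched.

Step 6
Reactants: 6 5-{[tert-butyl(dimethyl)silyl]oxy}-4-{[tert-butyl(dimethyl)silyl]oxymethyl}furan-3-carbaldehyde; 11 (6R)-6-hydroxy-2,6-dimethylocta-1,7-dien-3-one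
Product: 13 3-{[tert-butyl(dimethyl)silyl]oxymethyl}-4-{(3R)-3-[(5R)-5-ethenyl-2-methoxy-5-methyloxolan-2-yl]butanoyl}furan-2(5H)-one, via Stetter adduct 12 (not isolated)
Conditions: (5aS,10bR)-2-(pentafluorophenyl)-5a,10b-dihydro-4H,6H-indeno[2,1-b][1,2,4]triazolo[4,3-d][1,4]oxazin-2-ium tetrafluoroborate (20 mol%), i-Pr2NEt (20 mol%), THF, 23 °C; then MeOH, pyridinium p-toluenesulfonate (0.2 equiv), 0 °C to rt
Reagents that add atoms: methanol CO
Why: Proposed new method: the Breslow intermediate of the furan-3-carbaldehyde (acyl anion at C8) adds to the unsubstituted terminus C9 of the 1,1-disubstituted enone and the enolate is protonated at C10 by the adduct O–H inside the chiral carbene pocket, which sets 10R under catalyst control, the closest known chemistry being Stetter additions of furaldehydes to vinyl ketones and enantioselective intermolecular Stetter reactions of α-substituted acrylates whose stereocentre arises by proton transfer; the methanolic acid work-up then returns the butenolide and locks C1 as the cyclic methyl ketal (both anomers).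

Step 7
Reactants: 13 3-{[tert-butyl(dimethyl)silyl]oxymethyl}-4-{(3R)-3-[(5R)-5-ethenyl-2-methoxy-5-methyloxolan-2-yl]butanoyl}furan-2(5H)-one
Product: 14 3-{[tert-butyl(dimethyl)silyl]oxymethyl}-4-{(1R,3R)-3-[(5R)-5-ethenyl-2-methoxy-5-methyloxolan-2-yl]-1-hydroxybutyl}furan-2(5H)-one
Conditions: (S)-1-methyl-3,3-diphenyltetrahydro-1H,3H-pyrrolo[1,2-c][1,3,2]oxazaborole (0.3 equiv), catecholborane (1.8 equiv), toluene/CH2Cl2, −78 °C; MeOH, pH 7 buffer
Reagents that add atoms: none
Why: Corey–Bakshi–Shibata reduction of the enone-type ketone, with the butenolide carbon as the large and the CH2 as the small group, gives the 8R carbinol under reagent control, while catecholborane at −78 °C leaves the lactone, the ketal and the vinyl group alone.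

Step 8
Reactants: 15 (2R)-3-bromo-2-hydroxy-2-methylpropanoic acid
Product: 17 (2R)-3-chloro-2-hydroxy-2-methylpropanoic acid, via sodium methylglycidate 16 (not isolated)
Conditions: NaOH (2.1 equiv), H2O, 0 °C to rt; conc. HCl, 0 °C to rt
Reagents that add atoms: hydrogen chloride Cl
Why: intramolecular Williamson closure to the glycidate and chloride opening at the unhindered CH2 terminus exchange bromine for chlorine without touching the tertiary stereocentre, so the (R) descriptor is retained.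

Step 9
Reactants: 14 3-{[tert-butyl(dimethyl)silyl]oxymethyl}-4-{(1R,3R)-3-[(5R)-5-ethenyl-2-methoxy-5-methyloxolan-2-yl]-1-hydroxybutyl}furan-2(5H)-one; 17 (2R)-3-chloro-2-hydroxy-2-methylpropanoic acid
Product: 18 (1R,3R)-1-[4-{[tert-butyl(dimethyl)silyl]oxymethyl}-5-oxo-2,5-dihydrofuran-3-yl]-3-[(5R)-5-ethenyl-2-methoxy-5-methyloxolan-2-yl]butyl (2R)-3-chloro-2-hydroxy-2-methylpropanoate
Conditions: 17 (3 equiv), N-(3-dimethylaminopropyl)-N'-ethylcarbodiimide hydrochloride, 4-(dimethylamino)pyridine (0.3 equiv), CH2Cl2, 0 °C to rt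
Reagents that add atoms: none
Why: Steglich esterification acylates the only free secondary alcohol, the tertiary hydroxyl of the acid being too hindered to compete, and neither stereocentre is affected.

Step 10
Reactants: 18 (1R,3R)-1-[4-{[tert-butyl(dimethyl)silyl]oxymethyl}-5-oxo-2,5-dihydrofuran-3-yl]-3-[(5R)-5-ethenyl-2-methoxy-5-methyloxolan-2-yl]butyl (2R)-3-chloro-2-hydroxy-2-methylpropanoate
Product: 19 (1R,3R)-1-[4-{[tert-butyl(dimethyl)silyl]oxymethyl}-5-oxo-2,5-dihydrofuran-3-yl]-3-[(5R)-5-formyl-2-methoxy-5-methyloxolan-2-yl]butyl (2R)-3-chloro-2-hydroxy-2-methylpropanoate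
Conditions: O3, CH2Cl2, −78 °C (titrated to first blue); PPh3
Reagents that add atoms: ozone [O-][O+]=O
Why: ozonolysis of the monosubstituted vinyl group is much faster than attack on the tetrasubstituted α,β-unsaturated lactone and unmasks the non-enolisable C5 aldehyde on the quaternary C4 centre.

Step 11
Reactants: 19 (1R,3R)-1-[4-{[tert-butyl(dimethyl)silyl]oxymethyl}-5-oxo-2,5-dihydrofuran-3-yl]-3-[(5R)-5-formyl-2-methoxy-5-methyloxolan-2-yl]butyl (2R)-3-chloro-2-hydroxy-2-methylpropanoate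
Product: 20 (1S,4R,5E,8R,10R)-1,4-epoxy-1-methoxy-13-{[tert-butyl(dimethyl)silyl]oxy}germacra-5,7(11)-dien-12,6-olid-8-yl (2R)-3-chloro-2-hydroxy-2-methylpropanoate
Conditions: pyrrolidine (0.3 equiv), AcOH (1 equiv), MeOH/MeCN 1:4, 1 mM (syringe pump), 45 °C
Reagents that add atoms: none
Why: Proposed new method: the iminium ion of the aldehyde is attacked by the butenolide dienol at C6 and E1cB loss of pyrrolidine gives the γ-ylidene butenolide irreversibly, the closest known chemistry being amine- or base-mediated vinylogous aldol condensations of 2(5H)-furanones with aldehydes and Knoevenagel macrocyclisations; the base-inert C1 ketal blocks the competing six-ring closure, its anomers interconvert in acidic methanol so that the one with C10 and C5 cis closes, and the ring allows only the E-alkene.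

Step 12
Reactants: 20 (1S,4R,5E,8R,10R)-1,4-epoxy-1-methoxy-13-{[tert-butyl(dimethyl)silyl]oxy}germacra-5,7(11)-dien-12,6-olid-8-yl (2R)-3-chloro-2-hydroxy-2-methylpropanoate
Product: 21 (1S,4R,5E,8R,10R)-1,4-epoxy-1,13-dihydroxygermacra-5,7(11)-dien-12,6-olid-8-yl (2R)-3-chloro-2-hydroxy-2-methylpropanoate
Conditions: 48% aq. HF, MeCN, 0 °C
Reagents that add atoms: water O
Why: aqueous HF cleaves the primary silyl ether and hydrolyses the tertiary methyl ketal in one operation, and the transannular bridge allows the hemiketal only in the 1S configuration.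

Step 13
Reactants: 21 (1S,4R,5E,8R,10R)-1,4-epoxy-1,13-dihydroxygermacra-5,7(11)-dien-12,6-olid-8-yl (2R)-3-chloro-2-hydroxy-2-methylpropanoate
Product: 22 CNP0414417.2, (1S,4R,5E,8R,10R)-13-acetoxy-1,4-epoxy-1-hydroxygermacra-5,7(11)-dien-12,6-olid-8-yl (2R)-3-chloro-2-hydroxy-2-methylpropanoate
Conditions: Ac2O (1.2 equiv), pyridine, CH2Cl2, −20 to 0 °C
Reagents that add atoms: acetic anhydride CC(=O)OC(C)=O
Why: the primary allylic alcohol is acetylated selectively because the other two hydroxyls (hemiketal and side chain) are tertiary, and the labile allylic acetate is introduced last.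

**Compound list**

1 | 2-butyne-1,4-diol | OCC#CCO | starting material
2 | vinylmagnesium chloride | C=C[Mg]Cl | starting material
3 | 4-ethenyl-3-(hydroxymethyl)furan-2(5H)-one | O=C1OCC(C=C)=C1CO | intermediate
4 | 3-{[tert-butyl(dimethyl)silyl]oxymethyl}-4-ethenylfuran-2(5H)-one | O=C1OCC(C=C)=C1CO[Si](C)(C)C(C)(C)C | intermediate
5 | 4-{[tert-butyl(dimethyl)silyl]oxymethyl}-5-oxo-2,5-dihydrofuran-3-carbaldehyde | O=CC1=C(CO[Si](C)(C)C(C)(C)C)C(=O)OC1 | intermediate
6 | 5-{[tert-butyl(dimethyl)silyl]oxy}-4-{[tert-butyl(dimethyl)silyl]oxymethyl}furan-3-carbaldehyde | O=Cc1coc(O[Si](C)(C)C(C)(C)C)c1CO[Si](C)(C)C(C)(C)C | intermediate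
7 | (R)-(−)-linalool, (3R)-3,7-dimethylocta-1,6-dien-3-ol | CC(C)=CCC[C@@](C)(O)C=C | starting material
8 | (5R)-5-ethenyl-5-methyloxolan-2-ol (both anomers) | C=C[C@@]1(C)CCC(O)O1 | intermediate
9 | (5R)-5-ethenyl-5-methyloxolan-2-one (lavender lactone) | C=C[C@@]1(C)CCC(=O)O1 | intermediate
10 | isopropenylmagnesium bromide | CC(=C)[Mg]Br | starting material
11 | (6R)-6-hydroxy-2,6-dimethylocta-1,7-dien-3-one | C=C[C@](C)(O)CCC(=O)C(C)=C | intermediate
12 | (3R,7R)-1-[5-{[tert-butyl(dimethyl)silyl]oxy}-4-{[tert-butyl(dimethyl)silyl]oxymethyl}furan-3-yl]-7-hydroxy-3,7-dimethylnon-8-ene-1,4-dione | C=C[C@](C)(O)CCC(=O)[C@H](C)CC(=O)c1coc(O[Si](C)(C)C(C)(C)C)c1CO[Si](C)(C)C(C)(C)C | intermediate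
13 | 3-{[tert-butyl(dimethyl)silyl]oxymethyl}-4-{(3R)-3-[(5R)-5-ethenyl-2-methoxy-5-methyloxolan-2-yl]butanoyl}furan-2(5H)-one (both epimers at the ketal carbon) | C=C[C@@]1(C)CCC(OC)(O1)[C@H](C)CC(=O)C2=C(CO[Si](C)(C)C(C)(C)C)C(=O)OC2 | intermediate
14 | 3-{[tert-butyl(dimethyl)silyl]oxymethyl}-4-{(1R,3R)-3-[(5R)-5-ethenyl-2-methoxy-5-methyloxolan-2-yl]-1-hydroxybutyl}furan-2(5H)-one | C=C[C@@]1(C)CCC(OC)(O1)[C@H](C)C[C@@H](O)C2=C(CO[Si](C)(C)C(C)(C)C)C(=O)OC2 | intermediate
15 | (2R)-3-bromo-2-hydroxy-2-methylpropanoic acid | OC(=O)[C@@](C)(O)CBr | starting material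
16 | sodium (2S)-2-methyloxirane-2-carboxylate | [Na+].[O-]C(=O)[C@@]1(C)OC1 | intermediate
17 | (2R)-3-chloro-2-hydroxy-2-methylpropanoic acid | OC(=O)[C@@](C)(O)CCl | intermediate
18 | (1R,3R)-1-[4-{[tert-butyl(dimethyl)silyl]oxymethyl}-5-oxo-2,5-dihydrofuran-3-yl]-3-[(5R)-5-ethenyl-2-methoxy-5-methyloxolan-2-yl]butyl (2R)-3-chloro-2-hydroxy-2-methylpropanoate | C=C[C@@]1(C)CCC(OC)(O1)[C@H](C)C[C@@H](OC(=O)[C@@](C)(O)CCl)C2=C(CO[Si](C)(C)C(C)(C)C)C(=O)OC2 | intermediate
19 | (1R,3R)-1-[4-{[tert-butyl(dimethyl)silyl]oxymethyl}-5-oxo-2,5-dihydrofuran-3-yl]-3-[(5R)-5-formyl-2-methoxy-5-methyloxolan-2-yl]butyl (2R)-3-chloro-2-hydroxy-2-methylpropanoate | O=C[C@@]1(C)CCC(OC)(O1)[C@H](C)C[C@@H](OC(=O)[C@@](C)(O)CCl)C2=C(CO[Si](C)(C)C(C)(C)C)C(=O)OC2 | intermediate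
20 | 1-O-methyl-13-O-TBS macrocycle: (1S,4R,5E,8R,10R)-1,4-epoxy-1-methoxy-13-silyloxygermacra-5,7(11)-dien-12,6-olide 8-[(2R)-3-chloro-2-hydroxy-2-methylpropanoate] | CC(C)(C)[Si](C)(C)OCC1=C2/C(=C\[C@@]3(C)CC[C@](OC)(O3)[C@H](C)C[C@H]2OC(=O)[C@@](C)(O)CCl)OC1=O | intermediate
21 | 13-desacetyl target: (1S,4R,5E,8R,10R)-1,4-epoxy-1,13-dihydroxygermacra-5,7(11)-dien-12,6-olide 8-[(2R)-3-chloro-2-hydroxy-2-methylpropanoate] | OCC1=C2/C(=C\[C@@]3(C)CC[C@](O)(O3)[C@H](C)C[C@H]2OC(=O)[C@@](C)(O)CCl)OC1=O | intermediate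
22 | CNP0414417.2 | CC(=O)OCC1=C2/C(=C\[C@@]3(C)CC[C@](O)(O3)[C@H](C)C[C@H]2OC(=O)[C@@](C)(O)CCl)OC1=O | target

**Step count and risks**

Total: 13 steps. Longest linear sequence: 10 steps (1, 2, 3, 6, 7, 9, 10, 11, 12, 13).

Most likely to fail:

Step 6 (enantioselective Stetter union). Risks are low conversion with the α-substituted enone and weak control of C10 in the proton transfer. Fallback, setting out from 6 and 9 and returning at 13: C10 is taken from the chiral pool and the polarity of the union is turned round, with a homoenolate as the nucleophile. Methyl (2S)-3-iodo-2-methylpropanoate F1 is converted into its zinc homoenolate (Zn, LiCl, THF), transmetalated with ClTi(OiPr)3 and added to aldehyde 6; the adduct closes to the γ-lactone F2 (C8 epimers, of no consequence). The lithium enolate of 9 (LiN(SiMe3)2, THF, −78 °C) is acylated by F2 in a crossed Claisen condensation to give the β-keto lactone F3. Dess–Martin oxidation of the furyl carbinol gives the keto lactone F4. LiOH followed by buffered acid opens the lactone, removes the silyl ketene acetal and decarboxylates to the diketone F5, which MeOH with pyridinium p-toluenesulfonate converts into 13.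

Step 11 (ten-membered ring closure). Risks are insufficient acidity of the butenolide γ-CH2 under amine catalysis, oligomerisation, and slow ketal anomer exchange. Fallback, setting out from 18 and returning at 20: the ring is closed by an intramolecular Wittig olefination instead of a condensation. Radical bromination of 18 (N-bromosuccinimide, 2,2'-azobis(2-methylpropionitrile), PhCF3, 80 °C) gives the γ-bromobutenolide F6. Ozonolysis (O3, then Me2S) gives the bromo aldehyde F7. PPh3 in MeCN gives the phosphonium bromide F8, whose butenolide-stabilised ylide is formed with Et3N in dilute MeOH/MeCN containing a little AcOH and closes onto the aldehyde to give 20.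

Step 9 (esterification of a hindered carbinol with an unprotected α-hydroxy acid). Risks are N-acylurea formation and self-esterification of the acid. Fallback, setting out from 14 and 16 and returning at 18: the hydroxyl is carried as its epoxide. Sodium salt 16 is isolated by evaporation and coupled with 14 under Yamaguchi conditions (2,4,6-trichlorobenzoyl chloride, Et3N, then 4-(dimethylamino)pyridine) to give the epoxy ester F9; LiCl/AcOH in THF opens the epoxide at its CH2 terminus to give 18.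

**Further compounds**

F1 | step 6 | methyl (2S)-3-iodo-2-methylpropanoate | COC(=O)[C@H](C)CI
F2 | step 6 | (3R)-5-[5-{[tert-butyl(dimethyl)silyl]oxy}-4-{[tert-butyl(dimethyl)silyl]oxymethyl}furan-3-yl]-3-methyloxolan-2-one | C[C@@H]1CC(OC1=O)c1coc(O[Si](C)(C)C(C)(C)C)c1CO[Si](C)(C)C(C)(C)C
F3 | step 6 | (5R)-5-ethenyl-3-{(2R)-4-[5-{[tert-butyl(dimethyl)silyl]oxy}-4-{[tert-butyl(dimethyl)silyl]oxymethyl}furan-3-yl]-4-hydroxy-2-methylbutanoyl}-5-methyloxolan-2-one | C=C[C@@]1(C)CC(C(=O)[C@H](C)CC(O)c2coc(O[Si](C)(C)C(C)(C)C)c2CO[Si](C)(C)C(C)(C)C)C(=O)O1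
F4 | step 6 | (5R)-5-ethenyl-3-{(2R)-4-[5-{[tert-butyl(dimethyl)silyl]oxy}-4-{[tert-butyl(dimethyl)silyl]oxymethyl}furan-3-yl]-2-methyl-4-oxobutanoyl}-5-methyloxolan-2-one | C=C[C@@]1(C)CC(C(=O)[C@H](C)CC(=O)c2coc(O[Si](C)(C)C(C)(C)C)c2CO[Si](C)(C)C(C)(C)C)C(=O)O1
F5 | step 6 | 3-{[tert-butyl(dimethyl)silyl]oxymethyl}-4-[(3R,7R)-7-hydroxy-3,7-dimethyl-4-oxonon-8-enoyl]furan-2(5H)-one | C=C[C@](C)(O)CCC(=O)[C@H](C)CC(=O)C1=C(CO[Si](C)(C)C(C)(C)C)C(=O)OC1
F6 | step 11 | γ-bromobutenolide: 18 carrying bromine at the lactone CH (both epimers) | C=C[C@@]1(C)CCC(OC)(O1)[C@H](C)C[C@@H](OC(=O)[C@@](C)(O)CCl)C2=C(CO[Si](C)(C)C(C)(C)C)C(=O)OC2Br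
F7 | step 11 | bromo aldehyde: 19 carrying bromine at the lactone CH | O=C[C@@]1(C)CCC(OC)(O1)[C@H](C)C[C@@H](OC(=O)[C@@](C)(O)CCl)C2=C(CO[Si](C)(C)C(C)(C)C)C(=O)OC2Br
F8 | step 11 | triphenylphosphonium bromide of F7 (phosphorus at the lactone CH) | O=C[C@@]1(C)CCC(OC)(O1)[C@H](C)C[C@@H](OC(=O)[C@@](C)(O)CCl)C2=C(CO[Si](C)(C)C(C)(C)C)C(=O)OC2[P+](c3ccccc3)(c3ccccc3)c3ccccc3.[Br-]
F9 | step 9 | (1R,3R)-1-[4-{[tert-butyl(dimethyl)silyl]oxymethyl}-5-oxo-2,5-dihydrofuran-3-yl]-3-[(5R)-5-ethenyl-2-methoxy-5-methyloxolan-2-yl]butyl (2S)-2-methyloxirane-2-carboxylate | C=C[C@@]1(C)CCC(OC)(O1)[C@H](C)C[C@@H](OC(=O)[C@@]3(C)OC3)C2=C(CO[Si](C)(C)C(C)(C)C)C(=O)OC2
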